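**Retrosynthetic overview**
- The only strategic disconnection is the depside (aryl ester) C–O bond, giving 2,3,4-trihydroxy-6-methylbenzoic acid and commercial methyl 2,4-dihydroxy-3,6-dimethylbenzoate.
- The acid comes from 5-methylpyrogallol and CO2 by Kolbe–Schmitt carboxylation; the two free ring positions are equivalent, so only one regioisomer can form.
- The ester bond is made without classical protecting groups: an arylboronic acid masks the three phenols of the acid and activates its carboxyl group in the same flask.
- No ring is built. Both benzene rings are bought; only transient boron heterocycles (a dioxaborole and a dioxaborinone) form and are hydrolysed on work-up.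

Assumption: the target has no stereocentre and no stereogenic axis, so it is one achiral compound and no stereocontrol is needed. 5-Methylpyrogallol, methyl 2,4-dihydroxy-3,6-dimethylbenzoate and 3,4,5-trifluorophenylboronic acid are taken as commercial.

**Step 1**
Reactants: 1 5-methylpyrogallol (5-methylbenzene-1,2,3-triol)
Product: 3 2,3,4-trihydroxy-6-methylbenzoic acid, via potassium 2,3,4-trihydroxy-6-methylbenzoate 2 (not isolated)
Conditions: KHCO3 (5 equiv), degassed H2O, CO2 (1 atm, slow stream), 95 °C, 4 h; then 6 M HCl, 0 °C, pH 2; dry cold and use at once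
Reagents that add atoms: potassium hydrogen carbonate, [K+].OC(=O)[O-] (carboxyl carbon and the potassium of 2); carbon dioxide, O=C=O (atmosphere, same carboxyl source)
Why: Kolbe–Schmitt carboxylation of the phenoxide at C4/C6, which are equivalent, each ortho to one OH and para to another, and the only free ring positions, so a single regioisomer results as for pyrogallol itself; no stereocentre is formed.

**Step 2**
Reactants: 3 2,3,4-trihydroxy-6-methylbenzoic acid; 4 methyl 2,4-dihydroxy-3,6-dimethylbenzoate (1.1 equiv); 5 3,4,5-trifluorophenylboronic acid (2.1 equiv, recoverable template)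
Product: 8 methyl 2-hydroxy-3,6-dimethyl-4-[(2,3,4-trihydroxy-6-methylbenzoyl)oxy]benzoate (target), via bis(arylboronate) acyl donor 6 (not isolated), via boron-masked depside 7 (not isolated)
Conditions: 3, 5, PhF, reflux through 4 Å MS (Soxhlet), Ar, 1 h; then 4, DMAPO (10 mol %), reflux, 16 h; then MeOH/H2O, rt
Reagents that add atoms: none
Why: Proposed new method: boronic-acid-templated, protecting-group-free depside esterification – two equivalents of electron-poor 5 condense with 3 so that O3/O4 become a 1,3,2-dioxaborole and O2/CO2H a 1,3,2-dioxaborinin-4-one (6), which leaves no free OH on the acyl donor (no self-esterification, ring deactivated towards oxidation and protodecarboxylation) and turns the carboxyl into a cyclic acyloxyborane held coplanar with the ring, so attack perpendicular to the plane is not blocked by the 6-methyl group; DMAPO opens this mixed anhydride to an O-acyl-oxypyridinium that is captured by the only unhindered free hydroxyl in the flask, the 4-OH of 4 (its 2-OH is hydrogen-bonded to the ester and flanked by two substituents), forming the aryl ester C–O bond in 7, and hydrolytic work-up releases 8 and 5; the closest known reaction types are arylboronic acid/DMAPO-cocatalysed dehydrative condensation of carboxylic acids via acyloxyboranes, boric acid-catalysed direct esterification of phenols, and transient boronate masking of 1,2-diols during acylation, and what is new is one boron reagent acting as both mask and activator on a free polyhydroxysalicylic acid with a phenol as nucleophile; no stereocentre is formed.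

**Compound list**
1 | 5-methylpyrogallol (5-methylbenzene-1,2,3-triol) | Cc1cc(O)c(O)c(O)c1 | starting material
2 | potassium 2,3,4-trihydroxy-6-methylbenzoate | Cc1cc(O)c(O)c(O)c1C(=O)[O-].[K+] | intermediate
3 | 2,3,4-trihydroxy-6-methylbenzoic acid | Cc1cc(O)c(O)c(O)c1C(=O)O | intermediate
4 | methyl 2,4-dihydroxy-3,6-dimethylbenzoate (methyl β-orcinolcarboxylate) | COC(=O)c1c(C)cc(O)c(C)c1O | starting material
5 | 3,4,5-trifluorophenylboronic acid | OB(O)c1cc(F)c(F)c(F)c1 | starting material
6 | cyclic bis(3,4,5-trifluorophenylboronate) of 3: O3,O4-bridged 1,3,2-dioxaborole plus O2,carboxyl-bridged 1,3,2-dioxaborinin-4-one (acyloxyborane) on the same benzene ring | Cc1cc2OB(c3cc(F)c(F)c(F)c3)Oc2c2OB(c3cc(F)c(F)c(F)c3)OC(=O)c12 | intermediate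
7 | depside 8 carrying a B(3,4,5-trifluorophenyl) bridge across O3′/O4′ and a B(OH)(3,4,5-trifluorophenyl) group on O2′ | COC(=O)c1c(C)cc(OC(=O)c2c(C)cc3OB(c4cc(F)c(F)c(F)c4)Oc3c2OB(O)c2cc(F)c(F)c(F)c2)c(C)c1O | intermediate
8 | methyl 2-hydroxy-3,6-dimethyl-4-[(2,3,4-trihydroxy-6-methylbenzoyl)oxy]benzoate | COC(=O)c1c(C)cc(OC(=O)c2c(C)cc(O)c(O)c2O)c(C)c1O | target

**Total step count:** 2
**Longest linear sequence:** 2 steps (1 → 3 → 8)

**Steps most likely to fail** (the route has only two steps, so both are ranked, most risky first)

Step 2 (proposed new step). The chelated acyloxyborane in 6 may be too stable to acylate a phenol, or boron may not mask all three hydroxyls cleanly. The fallback uses known chemistry: the classical protected depside synthesis, setting out from 3 and 4 and coming back to the route at 8. Acid 3 is perbenzylated (BnBr, K2CO3, DMF, 60 °C, N2) to benzyl 2,3,4-tris(benzyloxy)-6-methylbenzoate F1. The hindered benzyl ester is cleaved with KOH in aqueous DMSO at 90 °C to potassium 2,3,4-tris(benzyloxy)-6-methylbenzoate F2, and acidification gives 2,3,4-tris(benzyloxy)-6-methylbenzoic acid F3. F3 is coupled with 4 through the mixed trifluoroacetic anhydride (TFAA, toluene, rt), which acylates only the 4-OH of 4, to give methyl 2-hydroxy-3,6-dimethyl-4-{[2,3,4-tris(benzyloxy)-6-methylbenzoyl]oxy}benzoate F4. Hydrogenolysis (H2, Pd/C, EtOAc, rt) then gives 8.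

Step 1. The carboxylation is reversible, the product acid decarboxylates easily, and the pyrogallol unit oxidises in basic solution. The fallback replaces the CO2 electrophile by a masked carboxyl introduced through Houben–Hoesch acylation, setting out from 1 and coming back to the route at 2 (and then 3). Compound 1 reacts with trichloroacetonitrile (ZnCl2, HCl gas, Et2O, 0 °C) to give 2,2,2-trichloro-1-(2,3,4-trihydroxy-6-methylphenyl)ethan-1-iminium chloride F5. Warm water hydrolyses it to 2,2,2-trichloro-1-(2,3,4-trihydroxy-6-methylphenyl)ethan-1-one F6. Haloform-type cleavage with cold aqueous KOH under N2 gives the potassium salt 2, and acidification with HCl as in step 1 gives 3.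

**Further compounds**
F1 | step 2 | benzyl 2,3,4-tris(benzyloxy)-6-methylbenzoate | Cc1cc(OCc2ccccc2)c(OCc2ccccc2)c(OCc2ccccc2)c1C(=O)OCc1ccccc1
F2 | step 2 | potassium 2,3,4-tris(benzyloxy)-6-methylbenzoate | Cc1cc(OCc2ccccc2)c(OCc2ccccc2)c(OCc2ccccc2)c1C(=O)[O-].[K+]
F3 | step 2 | 2,3,4-tris(benzyloxy)-6-methylbenzoic acid | Cc1cc(OCc2ccccc2)c(OCc2ccccc2)c(OCc2ccccc2)c1C(=O)O
F4 | step 2 | methyl 2-hydroxy-3,6-dimethyl-4-{[2,3,4-tris(benzyloxy)-6-methylbenzoyl]oxy}benzoate | COC(=O)c1c(C)cc(OC(=O)c2c(C)cc(OCc3ccccc3)c(OCc3ccccc3)c2OCc2ccccc2)c(C)c1O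
F5 | step 1 | 2,2,2-trichloro-1-(2,3,4-trihydroxy-6-methylphenyl)ethan-1-iminium chloride | Cc1cc(O)c(O)c(O)c1C(=[NH2+])C(Cl)(Cl)Cl.[Cl-]
F6 | step 1 | 2,2,2-trichloro-1-(2,3,4-trihydroxy-6-methylphenyl)ethan-1-one | Cc1cc(O)c(O)c(O)c1C(=O)C(Cl)(Cl)Cl
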